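**Plan** (ring A = methoxy/hydroxy benzene ring, ring C = dihydropyran, ring B = aryl group on C3, ring D = dimethylpyran)
1. After removal of two MOM groups, ring C (O1–C2–C3–C4–C4a–C8a) is cut at both O1–C8a and C4–C4a. This gives the aryne of ring A (triple bond C4a≡C8a) and a C2–C3–C4 unit that carries rings B and D, a masked alkoxide on C2 and a bromide on C4.
2. Enabling feature: O1 and C4 sit on neighbouring ring-A carbons and C4a is flanked by the C5 methoxy group. In the aryne this methoxy sends the alkoxide to the remote C8a and leaves the carbanion on C4a, which closes ring C onto C4.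
3. Forward: the ortho-silylaryl triflate of ring A is made from 5-bromovanillin (steps 1–4); its Br- and OH-bearing carbons become C8a and C4a. Ring B with ring D is made from 4-bromoresorcinol by propargyl Claisen rearrangement/electrocyclisation (steps 5–7).
4. The C3 unit is attached as a temporary oxetane (step 8). Its enantioselective opening with TMSBr (step 9) sets C3, the only stereocentre, and unmasks silyl ether and bromide in one move.
5. Ring C is closed last by the aryne annulation (step 10), acid removes the MOM groups (step 11), and no bond to C3 is made or broken after step 9.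

Key step: step 10

Assumption: for step 9 the antipode of the chiral squaramide is taken that delivers bromide to the CH2 group leading to (R)-17; both antipodes are accessible from the enantiomeric amino-acid and pyrrolidine building blocks of the catalyst.

**Route**

Step 1
Reactants: 1 5-bromovanillin (3-bromo-4-hydroxy-5-methoxybenzaldehyde)
Product: 2 2-bromo-6-methoxybenzene-1,4-diol
Conditions: H2O2 (30% aq, 1.2 equiv), NaOH (1 equiv), H2O, 0 °C to rt, N2
Reagents that add atoms: hydrogen peroxide (H2O2), OO
Why: Dakin oxidation, in which hydroperoxide adds to the para-hydroxybenzaldehyde, the aryl group migrates to oxygen and the aryl formate is hydrolysed in the basic medium, so that the formyl carbon is replaced by the future C7 oxygen.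

Step 2
Reactants: 2 2-bromo-6-methoxybenzene-1,4-diol
Product: 3 1-bromo-3-methoxy-2,5-bis(trimethylsilyloxy)benzene
Conditions: HMDS (1.5 equiv), THF, 70 °C; evaporation
Reagents that add atoms: hexamethyldisilazane (HMDS), C[Si](C)(C)N[Si](C)(C)C
Why: Silylation of both phenols with loss of ammonia should give the ortho O-silyl group needed for the silyl migration of step 3 and a temporary cap on the para oxygen.

Step 3
Reactants: 3 1-bromo-3-methoxy-2,5-bis(trimethylsilyloxy)benzene
Product: 6 4-hydroxy-2-methoxy-6-(trimethylsilyl)phenyl trifluoromethanesulfonate, via lithium phenoxide 4 (not isolated), via silyl ether triflate 5 (not isolated)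
Conditions: n-BuLi (1.05 equiv), THF, −78 °C; Tf2O (1.1 equiv), −78 °C; then 1 M HCl (aq)/THF, 0 °C
Reagents that add atoms: trifluoromethanesulfonic anhydride (Tf2O), O=S(=O)(OS(=O)(=O)C(F)(F)F)C(F)(F)F
Why: Bromine–lithium exchange gives an aryllithium ortho to the silyloxy group, a retro-Brook rearrangement (1,3 shift of silicon from oxygen to carbon) gives phenoxide 4, triflation gives 5, and dilute acid should cleave only the remaining aryl O–Si bond.

Step 4
Reactants: 6 4-hydroxy-2-methoxy-6-(trimethylsilyl)phenyl trifluoromethanesulfonate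
Product: 7 2-methoxy-4-(methoxymethoxy)-6-(trimethylsilyl)phenyl trifluoromethanesulfonate
Conditions: MOMCl (1.3 equiv), i-Pr2NEt (1.5 equiv), CH2Cl2, 0 °C to rt
Reagents that add atoms: chloromethyl methyl ether (MOMCl), COCCl
Why: O-alkylation of the free phenol with a hindered amine base that does not attack silicon should leave the ortho-silyl triflate unit intact and give a protecting group inert to fluoride, alkoxide and aryl anions.

Step 5
Reactants: 8 4-bromoresorcinol (4-bromobenzene-1,3-diol)
Product: 9 2-bromo-5-(methoxymethoxy)phenol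
Conditions: MOMCl (1.0 equiv), i-Pr2NEt (1.1 equiv), CH2Cl2, −20 to 0 °C
Reagents that add atoms: chloromethyl methyl ether (MOMCl), COCCl
Why: Mono-protection should go to the oxygen para to bromine, because the hydroxyl ortho to bromine is the more hindered one and is held in an O–H···Br hydrogen bond.

Step 6
Reactants: 9 2-bromo-5-(methoxymethoxy)phenol, 10 3-chloro-3-methylbut-1-yne
Product: 11 1-bromo-4-(methoxymethoxy)-2-[(2-methylbut-3-yn-2-yl)oxy]benzene
Conditions: DBU (1.3 equiv), CuCl2 (1 mol%), MeCN, 0 °C
Reagents that add atoms: none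
Why: Copper-catalysed propargylic etherification of the phenoxide (through a copper allenylidene) is the standard way to tertiary aryl propargyl ethers and tolerates the ortho bromide and the MOM ether.

Step 7
Reactants: 11 1-bromo-4-(methoxymethoxy)-2-[(2-methylbut-3-yn-2-yl)oxy]benzene
Product: 13 8-bromo-5-(methoxymethoxy)-2,2-dimethyl-2H-chromene, via allenyl phenol 12 (not isolated)
Conditions: N,N-diethylaniline, 150 °C
Reagents that add atoms: none
Why: The aromatic propargyl Claisen rearrangement ([3,3]) can only reach the free ortho carbon between the two oxygens (the other ortho carbon bears Br) and gives allenyl phenol 12, whose 1,5-hydrogen shift and oxa-6π electrocyclisation close ring D.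

Step 8
Reactants: 13 8-bromo-5-(methoxymethoxy)-2,2-dimethyl-2H-chromene, 14 3-iodooxetane
Product: 16 3-[5-(methoxymethoxy)-2,2-dimethyl-2H-chromen-8-yl]oxetane, via oxetan-3-ylzinc iodide 15 (not isolated)
Conditions: 14 (1.5 equiv), Zn dust (activated with 1,2-dibromoethane and TMSCl), LiCl, THF, 40 °C; then 13, Pd(OAc)2 (3 mol%), CPhos (6 mol%), THF/toluene, rt to 50 °C
Reagents that add atoms: none
Why: Negishi coupling, in which the secondary alkylzinc 15 transmetalates to the arylpalladium bromide formed from 13 and zerovalent palladium, while β-hydride elimination is suppressed because it would give a strained oxete.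

Step 9
Reactants: 16 3-[5-(methoxymethoxy)-2,2-dimethyl-2H-chromen-8-yl]oxetane
Product: 17 (R)-[3-bromo-2-[5-(methoxymethoxy)-2,2-dimethyl-2H-chromen-8-yl]propoxy]trimethylsilane
Conditions: TMSBr (1.2 equiv), chiral tert-leucine/arylpyrrolidine squaramide hydrogen-bond-donor catalyst (5 mol%), t-BuOMe, −78 °C; volatiles removed, no aqueous work-up
Reagents that add atoms: bromotrimethylsilane (TMSBr), C[Si](C)(C)Br
Why: Catalytic enantioselective desymmetrising ring opening of a 3-aryloxetane, in which the squaramide-bound bromide attacks one of the two enantiotopic CH2 groups of the O-silylated oxetanium ion (SN2), sets C3 without touching its bonds and gives silyl ether and bromide at once, while −78 °C and the much higher basicity of the oxetane oxygen should spare the aryl MOM ether.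

Step 10
Reactants: 17 (R)-[3-bromo-2-[5-(methoxymethoxy)-2,2-dimethyl-2H-chromen-8-yl]propoxy]trimethylsilane, 7 2-methoxy-4-(methoxymethoxy)-6-(trimethylsilyl)phenyl trifluoromethanesulfonate
Product: 21 (3R)-5-methoxy-7-(methoxymethoxy)-3-[5-(methoxymethoxy)-2,2-dimethyl-2H-chromen-8-yl]chromane, via potassium alkoxide 18 (not isolated), via aryne 19 (not isolated), via aryl anion 20 (not isolated)
Conditions: 7 (2 equiv), KF (5 equiv), 18-crown-6 (5 equiv), THF, 0 °C to rt, fluoride added in portions
Reagents that add atoms: none
Why: Proposed new method: fluoride removes the silyl groups of both partners, so that 7 loses triflate to give aryne 19 (C4a≡C8a of ring A) while 17 gives the proton-free alkoxide 18, which adds to the aryne carbon remote from the methoxy group (future C8a) because the inductively withdrawing C5 methoxy beside the triple bond distorts it and stabilises the carbanion developing on the adjacent carbon (future C4a), the OMOM group para to that carbon having no say. The aryl anion 20 then displaces the primary bromide in a 6-exo-tet SN2 closure (C4a–C4), so that ring C is completed with O1–C8a and C4a–C4 formed in one operation. The closest known reaction types are the annulations of arynes with ortho-hydroxychalcones or salicylates, in which the aryl anion born from oxygen addition is trapped by a tethered acceptor, and the Parham cyclialkylation of aryllithiums onto tethered alkyl halides; new here are an sp3 bromide as the internal trap and a silyl ether as the alkoxide source. No stereocentre is formed: C3 comes from step 9, no bond to it is made or broken and it carries no acidifying group, so its configuration should be retained. The step needs regioselective alkoxide addition (secured by the methoxy group), C-alkylation of 20 in preference to protonation (secured by the absence of any O–H, the alkoxide being released from a silyl ether in THF) and aryne capture in preference to 4-exo-tet reclosure of 18 to oxetane 16 (favoured by excess 7, a low alkoxide concentration and 0 °C; any 16 formed can be sent through step 9 again).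

Step 11
Reactants: 21 (3R)-5-methoxy-7-(methoxymethoxy)-3-[5-(methoxymethoxy)-2,2-dimethyl-2H-chromen-8-yl]chromane
Product: 22 (3R)-3-(5-hydroxy-2,2-dimethyl-2H-chromen-8-yl)-5-methoxychroman-7-ol
Conditions: 2 M HCl (aq), MeOH/THF, 45 °C
Reagents that add atoms: none
Why: Acid-catalysed acetal exchange with methanol should remove both aryl MOM ethers as dimethoxymethane under conditions that dimethylchromenes tolerate and that cannot ionise or enolise C3.

**Compound list**
1 | 5-bromovanillin (3-bromo-4-hydroxy-5-methoxybenzaldehyde) | COc1cc(C=O)cc(Br)c1O | starting material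
2 | 2-bromo-6-methoxybenzene-1,4-diol | COc1cc(O)cc(Br)c1O | intermediate
3 | 1-bromo-3-methoxy-2,5-bis(trimethylsilyloxy)benzene | COc1cc(O[Si](C)(C)C)cc(Br)c1O[Si](C)(C)C | intermediate
4 | lithium 2-methoxy-6-(trimethylsilyl)-4-(trimethylsilyloxy)phenolate | COc1cc(O[Si](C)(C)C)cc([Si](C)(C)C)c1[O-].[Li+] | intermediate
5 | 2-methoxy-6-(trimethylsilyl)-4-(trimethylsilyloxy)phenyl trifluoromethanesulfonate | COc1cc(O[Si](C)(C)C)cc([Si](C)(C)C)c1OS(=O)(=O)C(F)(F)F | intermediate
6 | 4-hydroxy-2-methoxy-6-(trimethylsilyl)phenyl trifluoromethanesulfonate | COc1cc(O)cc([Si](C)(C)C)c1OS(=O)(=O)C(F)(F)F | intermediate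
7 | 2-methoxy-4-(methoxymethoxy)-6-(trimethylsilyl)phenyl trifluoromethanesulfonate | COc1cc(OCOC)cc([Si](C)(C)C)c1OS(=O)(=O)C(F)(F)F | intermediate
8 | 4-bromoresorcinol (4-bromobenzene-1,3-diol) | Oc1ccc(Br)c(O)c1 | starting material
9 | 2-bromo-5-(methoxymethoxy)phenol | COCOc1ccc(Br)c(O)c1 | intermediate
10 | 3-chloro-3-methylbut-1-yne | C#CC(C)(C)Cl | starting material
11 | 1-bromo-4-(methoxymethoxy)-2-[(2-methylbut-3-yn-2-yl)oxy]benzene | COCOc1ccc(Br)c(OC(C)(C)C#C)c1 | intermediate
12 | 6-bromo-3-(methoxymethoxy)-2-(3-methylbuta-1,2-dien-1-yl)phenol | COCOc1ccc(Br)c(O)c1C=C=C(C)C | intermediate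
13 | 8-bromo-5-(methoxymethoxy)-2,2-dimethyl-2H-chromene | COCOc1ccc(Br)c2OC(C)(C)C=Cc12 | intermediate
14 | 3-iodooxetane | IC1COC1 | starting material
15 | oxetan-3-ylzinc iodide | I[Zn]C1COC1 | intermediate
16 | 3-[5-(methoxymethoxy)-2,2-dimethyl-2H-chromen-8-yl]oxetane | COCOc1ccc(C2COC2)c2OC(C)(C)C=Cc12 | intermediate
17 | (R)-[3-bromo-2-[5-(methoxymethoxy)-2,2-dimethyl-2H-chromen-8-yl]propoxy]trimethylsilane | C[Si](C)(C)OC[C@H](CBr)c1ccc(OCOC)c2C=CC(C)(C)Oc12 | intermediate
18 | potassium (R)-3-bromo-2-[5-(methoxymethoxy)-2,2-dimethyl-2H-chromen-8-yl]propan-1-olate | [K+].[O-]C[C@H](CBr)c1ccc(OCOC)c2C=CC(C)(C)Oc12 | intermediate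
19 | 3-methoxy-5-(methoxymethoxy)-1,2-didehydrobenzene (aryne) | COC1=CC(OCOC)=CC#C1 | intermediate
20 | [2-[(R)-3-bromo-2-[5-(methoxymethoxy)-2,2-dimethyl-2H-chromen-8-yl]propoxy]-6-methoxy-4-(methoxymethoxy)phenyl]potassium | [K+].COc1cc(OCOC)cc(OC[C@H](CBr)c2ccc(OCOC)c3C=CC(C)(C)Oc23)[c-]1 | intermediate
21 | (3R)-5-methoxy-7-(methoxymethoxy)-3-[5-(methoxymethoxy)-2,2-dimethyl-2H-chromen-8-yl]chromane | COc1cc(OCOC)cc2c1C[C@H](c1ccc(OCOC)c3c1OC(C)(C)C=C3)CO2 | intermediate
22 | (3R)-3-(5-hydroxy-2,2-dimethyl-2H-chromen-8-yl)-5-methoxychroman-7-ol | COc1cc(O)cc2c1C[C@H](c1ccc(O)c3c1OC(C)(C)C=C3)CO2 | target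

**Step count and risks**
Total steps: 11. Longest linear sequence: 7 (steps 5–11).

Steps most likely to fail:

1. Step 10 (proposed new method). What may go wrong: the alkoxide recloses to the oxetane by 4-exo-tet displacement before it meets the aryne, or the aryl anion is protonated or eliminates HBr across C3–C4 instead of alkylating. Fallback (cross-coupling, then Mitsunobu etherification; known chemistry): it sets out from 17 and comes back at 22. Purchased 5-methoxyresorcinol F1 is protected with MOMCl/i-Pr2NEt to 1-methoxy-3,5-bis(methoxymethoxy)benzene F2. NBS (MeCN, 0 °C) should brominate one of the two equivalent positions between OMe and OMOM to give 2-bromo-1-methoxy-3,5-bis(methoxymethoxy)benzene F3. Zinc insertion into the C–Br bond of 17 (Zn, LiCl, THF) gives the alkylzinc bromide F4, which is coupled with F3 (Pd(OAc)2, SPhos; Negishi coupling) to the C4–C4a linked silyl ether F5. HCl in methanol removes the TMS and the three MOM groups to give the phenolic alcohol F6. An intramolecular Mitsunobu etherification (PPh3, DIAD, THF, high dilution) with the only phenol ortho to the side chain then closes O1–C2 and gives 22.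

2. Step 9. What may go wrong: cleavage of the aryl MOM ether by TMSBr, or poor discrimination between the two enantiotopic CH2 groups because of the ortho-alkoxy substituent of the aryl group. Fallback (enzymatic desymmetrisation of a prochiral diol instead of oxetane opening): it sets out from 13 and comes back at 17. Pd-catalysed arylation of diethyl malonate with 13 (Pd(OAc)2, P(t-Bu)3, K3PO4, toluene) gives the diethyl arylmalonate F7, and LiAlH4 reduces it to the prochiral 2-arylpropane-1,3-diol F8. Monoacetylation with vinyl acetate and Burkholderia cepacia lipase is expected, by analogy with other 2-substituted propane-1,3-diols, to acetylate the pro-S arm and give the (S)-monoacetate F9; its configuration would be checked before going on. CBr4/PPh3 converts the free alcohol into the (R)-bromo acetate F10, DIBAL-H at −78 °C removes the acetate without forming a free alkoxide and gives the (R)-bromo alcohol F11, and TMSCl/Et3N gives 17.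

3. Step 5. What may go wrong: poor site selectivity between the two hydroxyl groups, or double protection. Fallback (steric differentiation with a bulky temporary silyl group, MOM introduced after the propargyl ether): it sets out from 8 and comes back at 11. TIPSCl/imidazole should silylate only the unhindered hydroxyl para to bromine and give 2-bromo-5-(triisopropylsilyloxy)phenol F12. Etherification with 10 (DBU, CuCl2, MeCN) gives the propargyl ether F13, TBAF frees the phenol 4-bromo-3-[(2-methylbut-3-yn-2-yl)oxy]phenol F14, and MOMCl/i-Pr2NEt gives 11.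

**Further compounds**
F1 | step 10 | 5-methoxyresorcinol (purchased) | COc1cc(O)cc(O)c1
F2 | step 10 | 1-methoxy-3,5-bis(methoxymethoxy)benzene | COc1cc(OCOC)cc(OCOC)c1
F3 | step 10 | 2-bromo-1-methoxy-3,5-bis(methoxymethoxy)benzene | COc1cc(OCOC)cc(OCOC)c1Br
F4 | step 10 | [(R)-2-[5-(methoxymethoxy)-2,2-dimethyl-2H-chromen-8-yl]-3-(trimethylsilyloxy)propyl]zinc bromide | C[Si](C)(C)OC[C@H](C[Zn]Br)c1ccc(OCOC)c2C=CC(C)(C)Oc12
F5 | step 10 | (R)-[2-[5-(methoxymethoxy)-2,2-dimethyl-2H-chromen-8-yl]-3-[2-methoxy-4,6-bis(methoxymethoxy)phenyl]propoxy]trimethylsilane | C[Si](C)(C)OC[C@H](Cc1c(OC)cc(OCOC)cc1OCOC)c1ccc(OCOC)c2C=CC(C)(C)Oc12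
F6 | step 10 | 4-[(R)-3-hydroxy-2-(5-hydroxy-2,2-dimethyl-2H-chromen-8-yl)propyl]-5-methoxybenzene-1,3-diol | OC[C@H](Cc1c(OC)cc(O)cc1O)c1ccc(O)c2C=CC(C)(C)Oc12
F7 | step 9 | diethyl 2-[5-(methoxymethoxy)-2,2-dimethyl-2H-chromen-8-yl]malonate | CCOC(=O)C(C(=O)OCC)c1ccc(OCOC)c2C=CC(C)(C)Oc12
F8 | step 9 | 2-[5-(methoxymethoxy)-2,2-dimethyl-2H-chromen-8-yl]propane-1,3-diol | OCC(CO)c1ccc(OCOC)c2C=CC(C)(C)Oc12
F9 | step 9 | (S)-3-hydroxy-2-[5-(methoxymethoxy)-2,2-dimethyl-2H-chromen-8-yl]propyl acetate | CC(=O)OC[C@H](CO)c1ccc(OCOC)c2C=CC(C)(C)Oc12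
F10 | step 9 | (R)-3-bromo-2-[5-(methoxymethoxy)-2,2-dimethyl-2H-chromen-8-yl]propyl acetate | CC(=O)OC[C@H](CBr)c1ccc(OCOC)c2C=CC(C)(C)Oc12
F11 | step 9 | (R)-3-bromo-2-[5-(methoxymethoxy)-2,2-dimethyl-2H-chromen-8-yl]propan-1-ol | OC[C@H](CBr)c1ccc(OCOC)c2C=CC(C)(C)Oc12
F12 | step 5 | 2-bromo-5-(triisopropylsilyloxy)phenol | CC(C)[Si](Oc1ccc(Br)c(O)c1)(C(C)C)C(C)C
F13 | step 5 | [4-bromo-3-[(2-methylbut-3-yn-2-yl)oxy]phenoxy]triisopropylsilane | CC(C)[Si](Oc1ccc(Br)c(OC(C)(C)C#C)c1)(C(C)C)C(C)C
F14 | step 5 | 4-bromo-3-[(2-methylbut-3-yn-2-yl)oxy]phenol | Oc1ccc(Br)c(OC(C)(C)C#C)c1
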